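Atom numbers below are eremophilane positions of the target: ring A = C1–C5 + C10, ring B = C5–C10; C3 carries the ester, C4 and C5 the methyl groups, C7 the isopropylidene group, C8 the ketone.
Retrosynthesis cuts, in order: the ester C–O bond; the C3–H bond (hydride to a C3 ketone); the C4–H bond (protonation of a C3=C4 silyl enol ether); the isopropylidene group (aldol/dehydration at C7); then C1=C2 and C3–C4 together, in one annulation of a ring B enone with an O-silylated two-carbon hydroxy aldehyde; finally ring B by Robinson annulation.
Enabling feature: C1 is the γ-carbon of the C9=C10–C8=O enone, so it can be carried as a vinylogous acidic methyl group, and C4 sits on the quaternary C5, so it can be carried as an acetyl C=O; after the first condensation at C1, C3 (next to oxygen) becomes the ε-carbon acid that closes ring A onto C4.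
Forward: ring B (step 1), ring A by a double aldol condensation (step 2), isopropylidene (steps 3–4), C4 and C3 stereocentres (steps 5–6), side-chain acid (steps 7–9), esterification (step 10).
Stereochemistry: C5 from an amino-acid-mediated desymmetrising aldol condensation; C4 and C3 from two hydrogen deliveries (kinetic C-protonation, then hydride) to the flat ring A from the face opposite the angular C5 methyl, which gives the all-cis O/Me/Me array; the side-chain centre from a chiral-pool alcohol.

Key step: step 2

Step 1
Reactants: 1 3-methylpentane-2,4-dione; 2 but-3-en-2-one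
Product: 4 (S)-4-acetyl-3,4-dimethylcyclohex-2-en-1-one, via triketone 3 (not isolated)
Conditions: Et3N (cat.), neat, 23 °C; then L-phenylalanine (0.3 equiv), (1S)-(+)-camphor-10-sulfonic acid (0.15 equiv), DMF, 23 → 70 °C
Reagents that add atoms: none
Why: Robinson annulation run as a Michael addition followed by a Hajos–Parrish–Eder–Sauer–Wiechert aldol condensation, in which the enamine of the unhindered side-chain methyl ketone of 3 adds to one of the two enantiotopic acetyl groups in the hydrogen-bonded transition state set by the L-amino acid, which should give the quaternary centre (C5) as S.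

Step 2
Reactants: 4 (S)-4-acetyl-3,4-dimethylcyclohex-2-en-1-one; 5 2-[(tert-butyldimethylsilyl)oxy]acetaldehyde
Product: 8 (S)-6-[(tert-butyldimethylsilyl)oxy]-4a,5-dimethyl-4,4a-dihydronaphthalen-2(3H)-one, via dienone 6 (not isolated), via aldol 7 (not isolated)
Conditions: 5 (2.5 equiv, added over 6 h), pyrrolidine (0.5 equiv), PhCO2H (0.5 equiv), 4 Å molecular sieves, PhMe, 50 → 90 °C
Reagents that add atoms: none
Why: Proposed new method: pyrrolidine condenses with the unhindered ring ketone (C8) to give the linear dienamine, whose exocyclic γ-carbon C1 adds to the iminium ion of 5, and loss of water gives dienone 6 (C1=C2); re-condensation gives the trienamine, whose ε-carbon C3 (the CH2 next to OSi) adds to the acetyl carbonyl C4, and the tertiary aldol 7 loses water by vinylogous E1cB elimination to leave the C3=C4 silyl enol ether of 8. The closest known reaction types are the amine-mediated vinylogous aldol condensation of 3-methylcyclohex-2-enones with aldehydes at the exocyclic methyl group and the intramolecular aldol condensation that closes the cyclohexenone in a Robinson annulation; new is their coupling in one flask through dienamine and trienamine intermediates. Ring A closes by a 6-(enolendo)-exo-trig aldol addition of C3 to C4, followed by dehydration. No new stereocentre is formed: C1 to C4 end up sp2 and C5 has no acidic hydrogen, so a flat ring A is handed on to the two face-selective hydrogen deliveries of steps 5 and 6. The step needs attack on 5 by C1 rather than by the ring CH2 next to C8 or the acetyl CH3, and cross- rather than self-condensation of 5; the first should be secured because the acetyl group on the quaternary C5 cannot form an enamine, dienamines of 3-methylcyclohexenones react with aldehydes at the γ-methyl carbon, and only the C1 adduct is drained by the irreversible ring closure, the second by slow addition of 5 and sieves that also protect the silyl enol ether. The E geometry of 6 does not block the closure, because C1–C2 is a single bond in the trienamine.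

Step 3
Reactants: 8 (S)-6-[(tert-butyldimethylsilyl)oxy]-4a,5-dimethyl-4,4a-dihydronaphthalen-2(3H)-one; 9 acetone
Product: 10 (3S,4aS)-6-[(tert-butyldimethylsilyl)oxy]-3-(2-hydroxypropan-2-yl)-4a,5-dimethyl-4,4a-dihydronaphthalen-2(3H)-one
Conditions: LiN(i-Pr)2 (1.1 equiv), THF, −78 °C; 9 (5 equiv), −78 °C; AcOH, −78 °C
Reagents that add atoms: none
Why: Kinetic deprotonation at the only α-CH2 of the ring ketone (C7) gives the cross-conjugated lithium enolate, which adds to acetone (aldol addition) on the face away from the angular methyl, while the silyl enol ether masks the second carbonyl; the new C7 centre is removed in step 4.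

Step 4
Reactants: 10 (3S,4aS)-6-[(tert-butyldimethylsilyl)oxy]-3-(2-hydroxypropan-2-yl)-4a,5-dimethyl-4,4a-dihydronaphthalen-2(3H)-one
Product: 12 (S)-6-[(tert-butyldimethylsilyl)oxy]-4a,5-dimethyl-3-(propan-2-ylidene)-4,4a-dihydronaphthalen-2(3H)-one, via mesylate 11 (not isolated)
Conditions: MsCl, Et3N, CH2Cl2, 0 °C; then 1,8-diazabicyclo[5.4.0]undec-7-ene (DBU), 23 °C
Reagents that add atoms: none
Why: Mesylation of the tertiary alcohol and E1cB elimination (aldol dehydration) should give the conjugated, tetrasubstituted isopropylidene enone, the thermodynamic position of this double bond.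

Step 5
Reactants: 12 (S)-6-[(tert-butyldimethylsilyl)oxy]-4a,5-dimethyl-3-(propan-2-ylidene)-4,4a-dihydronaphthalen-2(3H)-one
Product: 13 (4aR,5R)-4a,5-dimethyl-3-(propan-2-ylidene)-4,4a-dihydronaphthalene-2,6(3H,5H)-dione
Conditions: Bu4NF (1.1 equiv), AcOH (2 equiv), THF, −78 → −40 °C
Reagents that add atoms: none
Why: Fluoride cleaves the Si–O bond and the released enolate is protonated on C4 under kinetic control (buffered, cold) from the face opposite the angular C5 methyl, which should place the C4 methyl cis to it; this is the kinetic protonation of an enolate generated from a silyl enol ether.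

Step 6
Reactants: 13 (4aR,5R)-4a,5-dimethyl-3-(propan-2-ylidene)-4,4a-dihydronaphthalene-2,6(3H,5H)-dione
Product: 14 (4aR,5R,6S)-6-hydroxy-4a,5-dimethyl-3-(propan-2-ylidene)-4,4a,5,6-tetrahydronaphthalen-2(3H)-one
Conditions: NaBH4, CeCl3·7H2O, MeOH, −78 °C
Reagents that add atoms: none
Why: Luche reduction: 1,2-hydride addition to the C3 ketone, which is far less hindered than the cross-conjugated C8 ketone flanked by the isopropylidene group, from the face opposite both methyl groups should give the 3S alcohol with OH, C4-Me and C5-Me all cis, and the cold, non-basic medium should not epimerise C4.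

Step 7
Reactants: 15 (S)-2-methylbutan-1-ol
Product: 16 (S)-2-methylbutanal
Conditions: 2,2,6,6-tetramethylpiperidine-1-oxyl (cat.), KBr (cat.), NaOCl, NaHCO3, CH2Cl2/H2O, 0 °C
Reagents that add atoms: none
Why: Anelli oxidation (oxoammonium-mediated) stops at the aldehyde and, being fast at 0 °C near neutral pH, should leave the α-stereocentre intact.

Step 8
Reactants: 16 (S)-2-methylbutanal; 17 triethyl (E)-4-phosphonobut-2-enoate
Product: 18 ethyl (2E,4E,6S)-6-methylocta-2,4-dienoate
Conditions: 17, LiN(SiMe3)2, THF, −78 °C; then 16, −78 → 0 °C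
Reagents that add atoms: none
Why: Vinylogous Horner–Wadsworth–Emmons olefination, in which the stabilised phosphonate anion should form the new C4=C5 bond E while the crotonate double bond stays E, and cold addition protects the α-stereocentre of 16.

Step 9
Reactants: 18 ethyl (2E,4E,6S)-6-methylocta-2,4-dienoate
Product: 19 (2E,4E,6S)-6-methylocta-2,4-dienoic acid
Conditions: LiOH, THF/MeOH/H2O, 23 °C; then HCl (aq)
Reagents that add atoms: lithium hydroxide [Li+].[OH-]
Why: Saponification of the ethyl ester by acyl–oxygen cleavage, which touches neither the diene geometry nor the remote stereocentre.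

Step 10
Reactants: 14 (4aR,5R,6S)-6-hydroxy-4a,5-dimethyl-3-(propan-2-ylidene)-4,4a,5,6-tetrahydronaphthalen-2(3H)-one; 19 (2E,4E,6S)-6-methylocta-2,4-dienoic acid
Product: 21 (1R,2S,8aR)-1,8a-dimethyl-6-oxo-7-(propan-2-ylidene)-1,2,6,7,8,8a-hexahydronaphthalen-2-yl (2E,4E,6S)-6-methylocta-2,4-dienoate, via mixed anhydride 20 (not isolated)
Conditions: 19, 2,4,6-trichlorobenzoyl chloride, Et3N, THF, 23 °C; then 14, 4-(dimethylamino)pyridine, PhMe, 23 → 50 °C
Reagents that add atoms: none
Why: Yamaguchi esterification through mixed anhydride 20 should acylate the hindered secondary allylic alcohol with retention at C3, because the C3–O bond is not broken.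

Compound list
1 | 3-methylpentane-2,4-dione | CC(=O)C(C)C(C)=O | starting material
2 | but-3-en-2-one | CC(=O)C=C | starting material
3 | 3-acetyl-3-methylheptane-2,6-dione | CC(=O)CCC(C)(C(C)=O)C(C)=O | intermediate
4 | (S)-4-acetyl-3,4-dimethylcyclohex-2-en-1-one | CC(=O)[C@@]1(C)CCC(=O)C=C1C | intermediate
5 | 2-[(tert-butyldimethylsilyl)oxy]acetaldehyde | O=CCO[Si](C)(C)C(C)(C)C | starting material
6 | (S)-4-acetyl-3-[(E)-3-[(tert-butyldimethylsilyl)oxy]prop-1-en-1-yl]-4-methylcyclohex-2-en-1-one | CC(=O)[C@@]1(C)CCC(=O)C=C1/C=C/CO[Si](C)(C)C(C)(C)C | intermediate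
7 | (4aS)-6-[(tert-butyldimethylsilyl)oxy]-5-hydroxy-4a,5-dimethyl-4,4a,5,6-tetrahydronaphthalen-2(3H)-one (either configuration at C5 and C6; both dehydrate) | O=C1C=C2C=CC(O[Si](C)(C)C(C)(C)C)C(C)(O)[C@@]2(C)CC1 | intermediate
8 | (S)-6-[(tert-butyldimethylsilyl)oxy]-4a,5-dimethyl-4,4a-dihydronaphthalen-2(3H)-one | O=C1C=C2C=CC(O[Si](C)(C)C(C)(C)C)=C(C)[C@@]2(C)CC1 | intermediate
9 | acetone | CC(C)=O | starting material
10 | (3S,4aS)-6-[(tert-butyldimethylsilyl)oxy]-3-(2-hydroxypropan-2-yl)-4a,5-dimethyl-4,4a-dihydronaphthalen-2(3H)-one | O=C1C=C2C=CC(O[Si](C)(C)C(C)(C)C)=C(C)[C@@]2(C)C[C@H]1C(C)(C)O | intermediate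
11 | methanesulfonate of the tertiary alcohol 10 | O=C1C=C2C=CC(O[Si](C)(C)C(C)(C)C)=C(C)[C@@]2(C)C[C@H]1C(C)(C)OS(C)(=O)=O | intermediate
12 | (S)-6-[(tert-butyldimethylsilyl)oxy]-4a,5-dimethyl-3-(propan-2-ylidene)-4,4a-dihydronaphthalen-2(3H)-one | O=C1C=C2C=CC(O[Si](C)(C)C(C)(C)C)=C(C)[C@@]2(C)CC1=C(C)C | intermediate
13 | (4aR,5R)-4a,5-dimethyl-3-(propan-2-ylidene)-4,4a-dihydronaphthalene-2,6(3H,5H)-dione | O=C1C=C2C=CC(=O)[C@H](C)[C@@]2(C)CC1=C(C)C | intermediate
14 | (4aR,5R,6S)-6-hydroxy-4a,5-dimethyl-3-(propan-2-ylidene)-4,4a,5,6-tetrahydronaphthalen-2(3H)-one | O=C1C=C2C=C[C@H](O)[C@H](C)[C@@]2(C)CC1=C(C)C | intermediate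
15 | (S)-2-methylbutan-1-ol | CC[C@H](C)CO | starting material
16 | (S)-2-methylbutanal | CC[C@H](C)C=O | intermediate
17 | triethyl (E)-4-phosphonobut-2-enoate | CCOC(=O)/C=C/CP(=O)(OCC)OCC | starting material
18 | ethyl (2E,4E,6S)-6-methylocta-2,4-dienoate | CC[C@H](C)/C=C/C=C/C(=O)OCC | intermediate
19 | (2E,4E,6S)-6-methylocta-2,4-dienoic acid | CC[C@H](C)/C=C/C=C/C(=O)O | intermediate
20 | (2E,4E,6S)-6-methylocta-2,4-dienoic 2,4,6-trichlorobenzoic anhydride | CC[C@H](C)/C=C/C=C/C(=O)OC(=O)c1c(Cl)cc(Cl)cc1Cl | intermediate
21 | (1R,2S,8aR)-1,8a-dimethyl-6-oxo-7-(propan-2-ylidene)-1,2,6,7,8,8a-hexahydronaphthalen-2-yl (2E,4E,6S)-6-methylocta-2,4-dienoate (CNP0215744.1) | CC[C@H](C)/C=C/C=C/C(=O)O[C@H]1C=CC2=CC(=O)C(=C(C)C)C[C@]2(C)[C@H]1C | target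

Total step count: 10. Longest linear sequence: 7 (steps 1–6 and 10).

Steps most likely to fail

Step 2 (proposed new method). The dienamine may react at the ring CH2 or the acetyl methyl instead of C1, the aldehyde may self-condense, or the sequence may stall at the open dienone because the hindered acetyl carbonyl resists the second aldol. The fallback sets out from 4 and returns at 8, using known reactions only. Wohl–Ziegler bromination of the γ-methyl group (N-bromosuccinimide, 2,2′-azobis(2-methylpropionitrile), PhCF3, 80 °C) should give (S)-4-acetyl-3-(bromomethyl)-4-methylcyclohex-2-en-1-one F1. Michaelis–Arbuzov reaction with P(OEt)3 (neat, 110 °C) should give diethyl {[(6S)-6-acetyl-6-methyl-3-oxocyclohex-1-en-1-yl]methyl}phosphonate F2. Vinylogous Horner–Wadsworth–Emmons olefination of F2 with 5 (LiCl, DBU, MeCN) fixes the site of the first bond and should give dienone 6, now isolated. KOt-Bu (cat.) in t-BuOH/THF should then close ring A by intramolecular aldol condensation to 8.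

Step 5. Facial selectivity of the protonation rests only on the difference between the angular methyl and the ring B methylene, and the new centre can be lost by re-enolisation, since the cis-dimethyl ketone is expected to be the less stable epimer. The fallback sets out from 12 and returns at 13, replacing kinetic control by equilibration, separation and recycling. Desilylation (Bu4NF, AcOH, THF, 0 °C) without stereocontrol should give 13 together with its C4 epimer (4aR,5S)-4a,5-dimethyl-3-(propan-2-ylidene)-4,4a-dihydronaphthalene-2,6(3H,5H)-dione F3. The two are separated by chromatography, and F3 is re-equilibrated with DBU (cat.) in THF and resubmitted until converted into 13.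

Step 6. Hydride may enter from the face of the angular methyl, or the cross-conjugated carbonyl and the dienone may compete (over-reduction, conjugate reduction). The fallback sets out from 13 and returns at 21, and answers the facial problem by switching the esterification from retention to inversion. If the same reduction delivers the C3 epimer (4aR,5R,6R)-6-hydroxy-4a,5-dimethyl-3-(propan-2-ylidene)-4,4a,5,6-tetrahydronaphthalen-2(3H)-one F4, this alcohol is esterified with 19 under Mitsunobu conditions (PPh3, diisopropyl azodicarboxylate, THF, 0 °C). Inversion at C3 should give 21 directly.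

Further compounds
F1 | step 2 | (S)-4-acetyl-3-(bromomethyl)-4-methylcyclohex-2-en-1-one | CC(=O)[C@@]1(C)CCC(=O)C=C1CBr
F2 | step 2 | diethyl {[(6S)-6-acetyl-6-methyl-3-oxocyclohex-1-en-1-yl]methyl}phosphonate | CC(=O)[C@@]1(C)CCC(=O)C=C1CP(=O)(OCC)OCC
F3 | step 5 | (4aR,5S)-4a,5-dimethyl-3-(propan-2-ylidene)-4,4a-dihydronaphthalene-2,6(3H,5H)-dione | O=C1C=C2C=CC(=O)[C@@H](C)[C@@]2(C)CC1=C(C)C
F4 | step 6 | (4aR,5R,6R)-6-hydroxy-4a,5-dimethyl-3-(propan-2-ylidene)-4,4a,5,6-tetrahydronaphthalen-2(3H)-one | O=C1C=C2C=C[C@@H](O)[C@H](C)[C@@]2(C)CC1=C(C)C
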